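## Structural features

Labdane numbering is used throughout: ring A is C1–C5 and C10, ring B is C5–C10, the side chain is C11–C16 (C16 is the methyl on C13), C17 is the methyl on C8, C18 and C19 sit on C4, and C20 sits on C10.

The target is a trans-fused decalin with a 3-methylpentanoic acid chain on C9, methyl groups on C4, C8 and C10, and an angeloyloxymethyl group (C19) on C4. Four stereocentres, C4 (S), C5 (R), C9 (S) and C10 (R), are contiguous; C4 and C10 are quaternary and their axial substituents (C19 and C20) are 1,3-syn. The fifth stereocentre, C13 (S), is separated from the ring by C11 and C12 and can neither direct nor be directed by the ring stereocentres. Ring B holds the only ring alkene, the trisubstituted C7=C8, whose position must be fixed against the Δ8 and Δ8(17) isomers. The fragile groups are the (Z)-2-methylbut-2-enoate (isomerises to the E ester with acid, base or heat), the Δ7 alkene with its allylic C9–H (acid-induced migration) and the free acid. The real difficulty is the C9–C10 bond between a tertiary and a quaternary carbon, together with C5 and C4 set relative to C10, in a molecule whose two halves (ring A with C18–C20, and C9 with C11–C16) are of similar size. The key step exploits the fact that C10 is β to C4: with C4 as a carbonyl carbon, ring A is 3-methylcyclohex-2-enone and C10 is an electrophilic β-carbon that can accept C9 as an sp2 nucleophile. The enolate that results sits at C5, where C6 must be attached, and the C9=C11 alkene left behind is the acceptor through which C8 later closes ring B.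

## Logic of the disconnections

In one sentence: 15 is made by a catalytic enantioselective conjugate addition of the complete side-chain alkenyl nucleophile (from 11) to the ring-A enone 12 at C10, with the enolate captured at C5 by 4.

30 ⇒ 28 ⇒ 27 ⇒ 24 + 25. The C19–O acyl bond is cut and C15 is carried at the alcohol oxidation level under a silyl group. The Z enoate and a free acid would not survive the hydride, dissolving-metal and organoaluminium steps, so both are introduced at the very end. The gain is that 24 has no fragile group. The demand is acylation of a neopentyl axial alcohol without Z/E isomerisation, and a final oxidation that leaves the enoate and the Δ7 alkene untouched.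

24 ⇒ 23 ⇒ 21. The C4–C18 bond and the C5–H bond are cut (C19 is adjusted from ester to carbinol). Both ring-A stereocentres that flank C10 can be set in one reductive C-methylation of a C4=C5 enoate under the control of the C10 methyl. Two stereocentres, one quaternary, disappear and ring A becomes planar at C4 and C5. The demand is protonation at C5 anti to C20 and methylation at C4 from the α face.

21 ⇒ 20. The C4–C19 bond is cut. A C4 enol sulfonate is the direct descendant of a C4 carbonyl, which is what the key step needs. The demand is carbonylation of a hindered tetrasubstituted enol sulfonate.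

20 ⇒ 19. The C8–C9 bond is cut, which opens ring B. A σ-radical at C8, generated from a vinyl iodide, fixes the ring alkene at C7=C8 by construction and adds to the C9=C11 alkene that the side chain brings with it. Ring B and the C9 stereocentre disappear; what remains is a monocyclic ring A with one ring stereocentre. The demand is 6-exo closure on the alkene face that gives 9α-H.

19 ⇒ 17 ⇒ 15. No skeletal bond is cut; the C6 hydroxyl of 15 is removed by dehydration and conjugate reduction, which delivers the C4=C5 enolate regiospecifically. C5 stays planar from here to step 12, so its configuration never has to be controlled on the monocycle. The demand is 1,4- rather than 1,2-reduction.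

15 ⇒ 11 + 12 + 4 (key). The C9–C10 and C5–C6 bonds are cut. This divides the skeleton at its most hindered bond into two halves of seven carbons each plus a four-carbon unit, all simple, and leaves the quaternary C10 as the only stereocentre to be created. The demand is 1,4-addition of an alkenyl group to a β,β-disubstituted enone with catalyst control of the new quaternary centre, and capture of the hindered enolate before it equilibrates.

11 ⇒ 9 ⇒ 8 ⇒ 6 ⇒ 5. The C9=C(CH3)2 double bond of 5 is cut and C9–C11 is raised to an alkyne. C13 comes from the chiral pool with the correct configuration, and 5 already holds C9 and C11–C16. The demand is conversion of an aldehyde to the terminal alkyne with the same carbon count, without touching C13.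

4 ⇒ 3 ⇒ 1. The C8–I bond is cut. The four-carbon unit C6–C7–C8(–C17) is a butynol in which hydroxyl-directed hydrometalation places the halogen on C8.

## Other disconnections considered

Alternative 1: (the first that comes to mind) the biomimetic cut of C4–C5 and C9–C10 in an acyclic trienoate. The forward step is proton-initiated cation–olefin bicyclisation of methyl (3S,6E,10E,14Z)-16-acetoxy-3,7,11,15-tetramethylhexadeca-6,10,14-trienoate A1 to methyl 19-acetoxylabd-7-en-15-oate A2. The chosen plan is preferred on mechanistic grounds. The oxygenated carbon must sit Z on the terminal alkene of A1, where an allylic acetoxy group lowers the nucleophilicity of the initiating alkene and is itself prone to ionisation. Loss of the proton from the C8 cation would be expected to give Δ7, Δ8 and Δ8(17) isomers. C13 is too remote to choose between the two enantiomeric folds, so a chiral acid would have to control an initiating alkene of a type for which such control is doubtful.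

Alternative 2: a cut of the side chain at C11–C12, with the decalin as a preformed building block. The forward step is an sp3–sp3 coupling of 19-(tert-butyldimethylsilyloxy)-11-iododrim-7-ene A3 with a chiral five-carbon organometallic. The coupling step carries none of the difficulty: all four ring stereocentres, the Δ7 alkene and the C19 oxygen must already be present in A3. A3 would need a long linear sequence of annulation and functional-group steps, and the coupling takes place at a neopentyl-type carbon next to the quaternary C10.

Alternative 3: a cut of C9–C10 by a pericyclic ring closure. The forward step is the photochemical conrotatory 6π-electrocyclisation of the (Z)-triene A4, the mode by which previtamin D closes to the provitamin, to the 5,7-diene A5, followed by hydrogenation of the Δ5 bond. A4 is assembled convergently from a ring-A aldehyde and a chain phosphonium salt. Conrotation guarantees the anti relation of 9-H and the C10 methyl, but the two helical senses of the triene are distinguished only by the C4 methyl and silyloxymethyl groups, so the two faces are expected to be used about equally. In addition the closure competes with Z/E isomerisation and with photochemical reopening. The chosen plan sets C10 under catalyst control instead.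

Key step: step 7

Assumptions: (a) L* in step 7 is the aminophosphine Ph2P–N[CH(CH3)(2-naphthyl)]2; the sense of induction is set by the ligand antipode, and the antipode that gives (3R)-configured 14 is meant. (b) Compounds 1, 5, 12 and 25 are taken as commercial. (c) TBS = tert-butyldimethylsilyl.

## Steps

Step 1
Reactants: 1 but-2-yn-1-ol
Product: 3 (Z)-3-iodobut-2-en-1-ol, via cyclic sodium vinylalanate 2 (not isolated)
Conditions: NaAlH2(OCH2CH2OMe)2, THF, 0 °C to rt; then I2, −78 °C
Reagents that add atoms: iodine, II
Why: Hydroxyl-directed trans-hydroalumination places aluminium on C3 inside a five-membered chelate, and iodinolysis with retention gives the Z iodoalkene (hydroalumination–iodination of a propargylic alcohol).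

Step 2
Reactants: 3 (Z)-3-iodobut-2-en-1-ol
Product: 4 (Z)-3-iodobut-2-enal
Conditions: MnO2, CH2Cl2, rt
Reagents that add atoms: none
Why: Allylic oxidation on MnO2 is chemoselective; the alkene geometry is of no later consequence because the vinyl radical made from it in step 10 inverts freely.

Step 3
Reactants: 5 (S)-citronellol
Product: 6 tert-butyl{[(3S)-3,7-dimethyloct-6-en-1-yl]oxy}dimethylsilane
Conditions: TBSCl, imidazole, CH2Cl2, rt
Reagents that add atoms: tert-butyldimethylsilyl chloride, CC(C)(C)[Si](C)(C)Cl
Why: Standard silylation of the primary alcohol; the silyl ether tolerates the alane, hydride, radical, palladium and dissolving-metal steps that follow.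

Step 4
Reactants: 6 tert-butyl{[(3S)-3,7-dimethyloct-6-en-1-yl]oxy}dimethylsilane
Product: 8 (4S)-6-(tert-butyldimethylsilyloxy)-4-methylhexanal, via ozonide 7 (not isolated)
Conditions: O3, CH2Cl2, −78 °C; then PPh3, −78 °C to rt
Reagents that add atoms: ozone, [O-][O+]=O
Why: Ozonolysis of the trisubstituted alkene with reductive work-up leaves C9 as the aldehyde; C13 is γ to the carbonyl and cannot epimerise.

Step 5
Reactants: 8 (4S)-6-(tert-butyldimethylsilyloxy)-4-methylhexanal
Product: 9 (4S)-6-(tert-butyldimethylsilyloxy)-4-methylhex-1-en-1-yl trifluoromethanesulfonate (E/Z mixture)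
Conditions: Tf2O, 2,6-di-tert-butyl-4-methylpyridine, CH2Cl2, 0 °C to rt
Reagents that add atoms: trifluoromethanesulfonic anhydride, O=S(=O)(OS(=O)(=O)C(F)(F)F)C(F)(F)F
Why: O-Sulfonylation of the aldehyde in the presence of a hindered, non-nucleophilic pyridine gives the enol triflate; either alkene isomer serves in step 6.

Step 6
Reactants: 9 (4S)-6-(tert-butyldimethylsilyloxy)-4-methylhex-1-en-1-yl trifluoromethanesulfonate
Product: 11 tert-butyldimethyl{[(3S)-3-methylhex-5-yn-1-yl]oxy}silane, via lithium acetylide 10 (not isolated)
Conditions: LiN(i-Pr)2 (2.5 equiv), THF, −78 to 0 °C; then H2O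
Reagents that add atoms: none
Why: Base-induced loss of triflate (anti-elimination from the Z isomer, α-elimination with 1,2-hydride shift from the E isomer) gives the terminal alkyne with unchanged carbon count; the second equivalent of base holds it as the acetylide until work-up.

Step 7
Reactants: 11 tert-butyldimethyl{[(3S)-3-methylhex-5-yn-1-yl]oxy}silane; 12 3-methylcyclohex-2-en-1-one; 4 (Z)-3-iodobut-2-enal
Product: 15 (3R)-2-[(2Z)-1-hydroxy-3-iodobut-2-en-1-yl]-3-methyl-3-[(1E,4S)-6-(tert-butyldimethylsilyloxy)-4-methylhex-1-en-1-yl]cyclohexan-1-one (isomer mixture at C2 and at the carbinol carbon), via alkenylalane 13 (not isolated), via aluminium enolate 14 (not isolated)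
Conditions: 11, i-Bu2AlH, heptane, 50 °C; then 12, Cu(O2CC4H3S) (10 mol %), L* (11 mol %), Et2O, −30 °C; then 4, −78 to −30 °C; aq. NH4Cl
Reagents that add atoms: none
Why: cis-Hydroalumination of the terminal alkyne puts aluminium on C9 with E geometry; transmetalation to the chiral monovalent copper–aminophosphine complex gives an alkenylcopper that forms a π-complex with 12, adds oxidatively at C10 and eliminates reductively to the aluminium enolate 14. The closest known reaction type is the tandem hydroalumination/copper-catalysed asymmetric conjugate addition of alkenylalanes to 3-substituted cyclohexenones, which is established for methyl/alkenyl quaternary centres. No ring is closed; the step forms C9–C10 and then C5–C6, and so joins 18 of the 20 skeletal carbons. The C10 configuration is under catalyst control, because 12 is achiral and C13 is too far away to interfere. The selectivities needed are 1,4- over 1,2-addition (secured by copper), alkenyl over isobutyl transfer (the sp2 group transfers preferentially), and reaction of the enolate at C5 and not C3 (14 is formed regiospecifically and is used without equilibration). The hard aluminium enolate adds to the aldehyde carbonyl of 4 and not to its iodo-bearing β-carbon. The configurations created at C5 and C6 do not matter, since both carbons are made planar in steps 8 and 9.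

Step 8
Reactants: 15 (3R)-2-[(2Z)-1-hydroxy-3-iodobut-2-en-1-yl]-3-methyl-3-[(1E,4S)-6-(tert-butyldimethylsilyloxy)-4-methylhex-1-en-1-yl]cyclohexan-1-one
Product: 17 (3R)-2-[(2Z)-3-iodobut-2-en-1-ylidene]-3-methyl-3-[(1E,4S)-6-(tert-butyldimethylsilyloxy)-4-methylhex-1-en-1-yl]cyclohexan-1-one (geometry at the exocyclic C5=C6 bond not controlled), via allylic mesylate 16 (not isolated)
Conditions: MsCl, Et3N, CH2Cl2, 0 °C; then DBU, 0 °C to rt
Reagents that add atoms: none
Why: Mesylation and E1cB elimination of the aldol give the cross-conjugated dienone and erase the uncontrolled centres of 15; the geometry of the new alkene is erased in step 9.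

Step 9
Reactants: 17 (3R)-2-[(2Z)-3-iodobut-2-en-1-ylidene]-3-methyl-3-[(1E,4S)-6-(tert-butyldimethylsilyloxy)-4-methylhex-1-en-1-yl]cyclohexan-1-one
Product: 19 (3R)-2-[(2Z)-3-iodobut-2-en-1-yl]-3-methyl-3-[(1E,4S)-6-(tert-butyldimethylsilyloxy)-4-methylhex-1-en-1-yl]cyclohex-1-en-1-yl trifluoromethanesulfonate, via lithium enolate 18 (not isolated)
Conditions: LiBH(s-Bu)3, THF, −78 °C; then PhNTf2, −78 °C to rt
Reagents that add atoms: N-phenylbis(trifluoromethanesulfonimide), O=S(=O)(N(c1ccccc1)S(=O)(=O)C(F)(F)F)C(F)(F)F
Why: The s-cis exocyclic enone takes hydride from the bulky borohydride at the unhindered C6 rather than at the δ-carbon C8, which carries iodine and methyl; O-triflation of the resulting enolate fixes the C4=C5 double bond regiospecifically (conjugate reduction–enolate triflation).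

Step 10
Reactants: 19 (3R)-2-[(2Z)-3-iodobut-2-en-1-yl]-3-methyl-3-[(1E,4S)-6-(tert-butyldimethylsilyloxy)-4-methylhex-1-en-1-yl]cyclohex-1-en-1-yl trifluoromethanesulfonate
Product: 20 (9S,10R,13S)-15-(tert-butyldimethylsilyloxy)-18,19-dinorlabda-4,7-dien-4-yl trifluoromethanesulfonate
Conditions: (Me3Si)3SiH, AIBN, PhMe (0.01 M), 90 °C, slow addition
Reagents that add atoms: none
Why: Iodine abstraction gives the σ-vinyl radical at C8, which closes ring B by 6-exo-trig addition to C9 of the E alkene, and the C11 radical is reduced by the silane (vinyl radical cyclisation); the ring alkene is C7=C8 by construction. With C9 pseudo-equatorial on the half-chair of ring A, C8 must approach gauche to C20 and anti to C1. The alkene rotamer that puts the small C20 methyl rather than C5 next to the vinylic C11–H (least 1,3-allylic strain) exposes the face that gives 9α-H.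

Step 11
Reactants: 20 (9S,10R,13S)-15-(tert-butyldimethylsilyloxy)-18,19-dinorlabda-4,7-dien-4-yl trifluoromethanesulfonate
Product: 21 methyl (9S,10R,13S)-15-(tert-butyldimethylsilyloxy)-18-norlabda-4,7-dien-19-oate
Conditions: Pd(OAc)2, PPh3, CO (1 atm), MeOH, Et3N, DMF, 60 °C
Reagents that add atoms: carbon monoxide, [C-]#[O+]; methanol, CO
Why: Oxidative addition of zerovalent palladium into the enol triflate, CO insertion and methanolysis give the tetrasubstituted enoate (carbonylation of an enol triflate); the Δ7 alkene and the silyl ether are inert.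

Step 12
Reactants: 21 methyl (9S,10R,13S)-15-(tert-butyldimethylsilyloxy)-18-norlabda-4,7-dien-19-oate
Product: 23 methyl (4S,5R,9S,10R,13S)-15-(tert-butyldimethylsilyloxy)labd-7-en-19-oate, via lithium ester enolate 22 (not isolated)
Conditions: Li (2.2 equiv), NH3(l)/THF, t-BuOH (1 equiv), −78 °C; then MeI, −78 to −33 °C; NH4Cl
Reagents that add atoms: iodomethane, CI
Why: Two-electron reduction of the enoate and protonation at C5, axial and anti to the C10 methyl as in the dissolving-metal reduction of ring-fusion enones, give the trans-fused ester enolate. Methyl iodide then attacks C4 from the α (equatorial) face because the β face is screened by the 1,3-diaxial C20 methyl, which leaves the ester axial as C19 (reductive alkylation of an α,β-unsaturated ester); the isolated Δ7 alkene is not reduced.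

Step 13
Reactants: 23 methyl (4S,5R,9S,10R,13S)-15-(tert-butyldimethylsilyloxy)labd-7-en-19-oate
Product: 24 (4S,5R,9S,10R,13S)-15-(tert-butyldimethylsilyloxy)labd-7-en-19-ol
Conditions: LiAlH4, THF, 0 °C to reflux
Reagents that add atoms: none
Why: Hydride reduction of the hindered axial ester to the neopentyl alcohol; no stereocentre is touched.

Step 14
Reactants: 24 (4S,5R,9S,10R,13S)-15-(tert-butyldimethylsilyloxy)labd-7-en-19-ol; 25 angelic acid [(2Z)-2-methylbut-2-enoic acid]
Product: 27 (4S,5R,9S,10R,13S)-15-(tert-butyldimethylsilyloxy)labd-7-en-19-yl (2Z)-2-methylbut-2-enoate, via mixed anhydride 26 (not isolated)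
Conditions: 25, 2,4,6-trichlorobenzoyl chloride, Et3N, PhMe, rt; then 24, DMAP, PhMe, 75 °C
Reagents that add atoms: none
Why: Yamaguchi esterification: the mixed anhydride acylates the hindered neopentyl alcohol under DMAP catalysis, a protocol that carries the Z acid into its esters with little isomerisation to the E isomer.

Step 15
Reactants: 27 (4S,5R,9S,10R,13S)-15-(tert-butyldimethylsilyloxy)labd-7-en-19-yl (2Z)-2-methylbut-2-enoate
Product: 28 (4S,5R,9S,10R,13S)-15-hydroxylabd-7-en-19-yl (2Z)-2-methylbut-2-enoate
Conditions: HF·pyridine, THF/pyridine, 0 °C to rt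
Reagents that add atoms: none
Why: Buffered fluoride cleaves the primary silyl ether; the Z enoate and the Δ7 alkene are stable to these conditions.

Step 16
Reactants: 28 (4S,5R,9S,10R,13S)-15-hydroxylabd-7-en-19-yl (2Z)-2-methylbut-2-enoate
Product: 30 (4S,5R,9S,10R,13S)-19-[(2Z)-2-methylbut-2-enoyloxy]labd-7-en-15-oic acid (CNP0180171.1), via aldehyde 29 (not isolated)
Conditions: TEMPO (cat.), PhI(OAc)2, MeCN/H2O, rt
Reagents that add atoms: water, O
Why: Oxoammonium-catalysed oxidation of the primary alcohol to the aldehyde, whose hydrate is oxidised on to the acid; the medium is neither basic nor strongly acidic, so the Z ester and the trisubstituted alkene should survive.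

## Compound list

1 | but-2-yn-1-ol | CC#CCO | starting material
2 | sodium 2,2-bis(2-methoxyethoxy)-3-methyl-2,5-dihydro-1,2-oxaluminol-2-uide (cyclic vinylalanate) | CC1=CCO[Al-]1(OCCOC)OCCOC.[Na+] | intermediate (not isolated)
3 | (Z)-3-iodobut-2-en-1-ol | C/C(I)=C/CO | intermediate
4 | (Z)-3-iodobut-2-enal | C/C(I)=C/C=O | intermediate
5 | (S)-citronellol [(3S)-3,7-dimethyloct-6-en-1-ol] | CC(C)=CCC[C@H](C)CCO | starting material
6 | tert-butyl{[(3S)-3,7-dimethyloct-6-en-1-yl]oxy}dimethylsilane | CC(C)=CCC[C@H](C)CCO[Si](C)(C)C(C)(C)C | intermediate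
7 | 3,3-dimethyl-5-[(3S)-5-(tert-butyldimethylsilyloxy)-3-methylpentyl]-1,2,4-trioxolane (ozonide, epimers at the ring carbon) | CC1(C)OOC(CC[C@H](C)CCO[Si](C)(C)C(C)(C)C)O1 | intermediate (not isolated)
8 | (4S)-6-(tert-butyldimethylsilyloxy)-4-methylhexanal | O=CCC[C@H](C)CCO[Si](C)(C)C(C)(C)C | intermediate
9 | (4S)-6-(tert-butyldimethylsilyloxy)-4-methylhex-1-en-1-yl trifluoromethanesulfonate (E/Z mixture) | O=S(=O)(OC=CC[C@H](C)CCO[Si](C)(C)C(C)(C)C)C(F)(F)F | intermediate
10 | lithium (4S)-6-(tert-butyldimethylsilyloxy)-4-methylhex-1-yn-1-ide | [Li]C#CC[C@H](C)CCO[Si](C)(C)C(C)(C)C | intermediate (not isolated)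
11 | tert-butyldimethyl{[(3S)-3-methylhex-5-yn-1-yl]oxy}silane | C#CC[C@H](C)CCO[Si](C)(C)C(C)(C)C | intermediate
12 | 3-methylcyclohex-2-en-1-one | CC1=CC(=O)CCC1 | starting material
13 | [(1E,4S)-6-(tert-butyldimethylsilyloxy)-4-methylhex-1-en-1-yl]bis(2-methylpropyl)alumane | CC(C)C[Al](CC(C)C)/C=C/C[C@H](C)CCO[Si](C)(C)C(C)(C)C | intermediate (not isolated)
14 | ({(3R)-3-methyl-3-[(1E,4S)-6-(tert-butyldimethylsilyloxy)-4-methylhex-1-en-1-yl]cyclohex-1-en-1-yl}oxy)bis(2-methylpropyl)alumane | CC(C)C[Al](CC(C)C)OC1=C[C@@](C)(/C=C/C[C@H](C)CCO[Si](C)(C)C(C)(C)C)CCC1 | intermediate (not isolated)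
15 | (3R)-2-[(2Z)-1-hydroxy-3-iodobut-2-en-1-yl]-3-methyl-3-[(1E,4S)-6-(tert-butyldimethylsilyloxy)-4-methylhex-1-en-1-yl]cyclohexan-1-one (isomer mixture at C2 and the carbinol carbon) | O=C1CCC[C@](C)(/C=C/C[C@H](C)CCO[Si](C)(C)C(C)(C)C)C1C(O)/C=C(/C)I | intermediate
16 | methanesulfonate of 15 | O=C1CCC[C@](C)(/C=C/C[C@H](C)CCO[Si](C)(C)C(C)(C)C)C1C(OS(C)(=O)=O)/C=C(/C)I | intermediate (not isolated)
17 | (3R)-2-[(2Z)-3-iodobut-2-en-1-ylidene]-3-methyl-3-[(1E,4S)-6-(tert-butyldimethylsilyloxy)-4-methylhex-1-en-1-yl]cyclohexan-1-one (exocyclic alkene geometry not controlled) | O=C1CCC[C@](C)(/C=C/C[C@H](C)CCO[Si](C)(C)C(C)(C)C)C1=C/C=C(/C)I | intermediate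
18 | lithium (3R)-2-[(2Z)-3-iodobut-2-en-1-yl]-3-methyl-3-[(1E,4S)-6-(tert-butyldimethylsilyloxy)-4-methylhex-1-en-1-yl]cyclohex-1-en-1-olate | [Li]OC1=C(C/C=C(/C)I)[C@@](C)(/C=C/C[C@H](C)CCO[Si](C)(C)C(C)(C)C)CCC1 | intermediate (not isolated)
19 | (3R)-2-[(2Z)-3-iodobut-2-en-1-yl]-3-methyl-3-[(1E,4S)-6-(tert-butyldimethylsilyloxy)-4-methylhex-1-en-1-yl]cyclohex-1-en-1-yl trifluoromethanesulfonate | O=S(=O)(OC1=C(C/C=C(/C)I)[C@@](C)(/C=C/C[C@H](C)CCO[Si](C)(C)C(C)(C)C)CCC1)C(F)(F)F | intermediate
20 | (9S,10R,13S)-15-(tert-butyldimethylsilyloxy)-18,19-dinorlabda-4,7-dien-4-yl trifluoromethanesulfonate | O=S(=O)(OC1=C2CC=C(C)[C@H](CC[C@H](C)CCO[Si](C)(C)C(C)(C)C)[C@@]2(C)CCC1)C(F)(F)F | intermediate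
21 | methyl (9S,10R,13S)-15-(tert-butyldimethylsilyloxy)-18-norlabda-4,7-dien-19-oate | COC(=O)C1=C2CC=C(C)[C@H](CC[C@H](C)CCO[Si](C)(C)C(C)(C)C)[C@@]2(C)CCC1 | intermediate
22 | lithium enolate (C4=C19 ketene acetal) of methyl (5R,9S,10R,13S)-15-(tert-butyldimethylsilyloxy)-18-norlabd-7-en-19-oate | COC(O[Li])=C1CCC[C@]2(C)[C@@H](CC[C@H](C)CCO[Si](C)(C)C(C)(C)C)C(C)=CC[C@@H]12 | intermediate (not isolated)
23 | methyl (4S,5R,9S,10R,13S)-15-(tert-butyldimethylsilyloxy)labd-7-en-19-oate | COC(=O)[C@@]1(C)CCC[C@]2(C)[C@@H](CC[C@H](C)CCO[Si](C)(C)C(C)(C)C)C(C)=CC[C@@H]12 | intermediate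
24 | (4S,5R,9S,10R,13S)-15-(tert-butyldimethylsilyloxy)labd-7-en-19-ol | OC[C@@]1(C)CCC[C@]2(C)[C@@H](CC[C@H](C)CCO[Si](C)(C)C(C)(C)C)C(C)=CC[C@@H]12 | intermediate
25 | angelic acid [(2Z)-2-methylbut-2-enoic acid] | C/C=C(/C)C(=O)O | starting material
26 | (2Z)-2-methylbut-2-enoic 2,4,6-trichlorobenzoic anhydride | C/C=C(/C)C(=O)OC(=O)c1c(Cl)cc(Cl)cc1Cl | intermediate (not isolated)
27 | (4S,5R,9S,10R,13S)-15-(tert-butyldimethylsilyloxy)labd-7-en-19-yl (2Z)-2-methylbut-2-enoate | C/C=C(/C)C(=O)OC[C@@]1(C)CCC[C@]2(C)[C@@H](CC[C@H](C)CCO[Si](C)(C)C(C)(C)C)C(C)=CC[C@@H]12 | intermediate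
28 | (4S,5R,9S,10R,13S)-15-hydroxylabd-7-en-19-yl (2Z)-2-methylbut-2-enoate | C/C=C(/C)C(=O)OC[C@@]1(C)CCC[C@]2(C)[C@@H](CC[C@H](C)CCO)C(C)=CC[C@@H]12 | intermediate
29 | (4S,5R,9S,10R,13S)-15-oxolabd-7-en-19-yl (2Z)-2-methylbut-2-enoate | C/C=C(/C)C(=O)OC[C@@]1(C)CCC[C@]2(C)[C@@H](CC[C@H](C)CC=O)C(C)=CC[C@@H]12 | intermediate (not isolated)
30 | (4S,5R,9S,10R,13S)-19-[(2Z)-2-methylbut-2-enoyloxy]labd-7-en-15-oic acid | C/C=C(/C)C(=O)OC[C@@]1(C)CCC[C@]2(C)[C@@H](CC[C@H](C)CC(=O)O)C(C)=CC[C@@H]12 | target

## Step count and least certain steps

Total step count: 16 (steps 1–2 prepare 4; steps 3–16 form the main line).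
Longest linear sequence: 14 steps (5 to 30, steps 3–16).

Step 7 (key step). The most likely failure is slow alkenyl transfer to the hindered β,β-disubstituted enone. That would let uncatalysed, non-selective addition or 1,2-addition compete and erode the enantiomeric purity at C10. The crowded enolate may also be captured incompletely by the enal. Fallback (sets out from 11, returns at 15): the asymmetric bond formation is moved from C9–C10 to C10–C20. The alane 13 made from 11 would be quenched with I2 to give the (E)-alkenyl iodide F1. Iodine–lithium exchange (t-BuLi, Et2O, −78 °C), addition to 3-ethoxycyclohex-2-en-1-one and acidic work-up would give the dienone F2. A 1,4-selective copper-catalysed addition of MeMgBr (Cu(OTf)2, chiral imidazolinium salt as carbene precursor, Et2O, −30 °C) would create the quaternary centre and give the bromomagnesium enolate F3, which would be intercepted with 4 to reach 15.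

Step 10. The vinyl radical may capture hydrogen before it cyclises, or it may attack the other face of the C9=C11 alkene, because ring A is not conformationally locked while C5 is planar; the second process would give the C9 epimer. Fallback (sets out from 17, returns at 20): the ring closure would be run on a saturated ring A. 17 would be reduced at C6 with LiBH(s-Bu)3 and the enolate quenched with water to give the ketone F5 (C5 epimers). Its radical cyclisation under the step 10 conditions passes through a chair-like decalin transition state with the C10 methyl axial and would give the decalone F6. Thermodynamic enol triflation towards the ring-fusion carbon (Tf2O, 2,6-di-tert-butyl-4-methylpyridine) would then converge both C5 epimers on 20.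

Step 9. Hydride may attack the carbonyl carbon (1,2-reduction) instead of C6, which would leave no enolate to triflate. Fallback (sets out from 17, returns at 19): the enolate equivalent would be made by transition-metal hydrosilylation instead of hydride addition. RhCl(PPh3)3-catalysed 1,4-addition of Et3SiH to 17 would give the triethylsilyl enol ether F4, and fluoride-mediated exchange (CsF, PhNTf2, DME) would convert it into 19.

Step 12. The ester group may be over-reduced by the dissolving metal before the enolate is alkylated, and protonation at C5 from the β face would lead to the cis-fused isomer. Fallback (sets out from 20, returns at 24): the reduction would be run on a carboxylate, which cannot be over-reduced. Hydroxycarbonylation of 20 (Pd(OAc)2, PPh3, CO, KOAc, aqueous DMF) would give the unsaturated acid F7. Li/NH3 reduction of its lithium salt and C-methylation of the resulting dianion with MeI would give the saturated acid F8, which LiAlH4 would reduce to 24.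

Step 14. The Z acyl group may isomerise to the E isomer during the slow acylation of the neopentyl alcohol at 75 °C, through reversible conjugate addition of the nucleophilic catalyst. Fallback (sets out from 24, returns at 27): the Z alkene would be built on the alcohol instead of being carried through the acylation. Esterification of 24 with 2-[bis(2,2,2-trifluoroethoxy)phosphoryl]propanoic acid (DCC, DMAP, CH2Cl2) would give the phosphonate ester F9. Still–Gennari olefination with acetaldehyde (KN(SiMe3)2, 18-crown-6, THF, −78 °C) would then give 27 with Z selectivity.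

## Further compounds

F1 | step 7 | tert-butyl{[(3S,5E)-6-iodo-3-methylhex-5-en-1-yl]oxy}dimethylsilane | I/C=C/C[C@H](C)CCO[Si](C)(C)C(C)(C)C
F2 | step 7 | 3-[(1E,4S)-6-(tert-butyldimethylsilyloxy)-4-methylhex-1-en-1-yl]cyclohex-2-en-1-one | O=C1C=C(/C=C/C[C@H](C)CCO[Si](C)(C)C(C)(C)C)CCC1
F3 | step 7 | bromomagnesium (3R)-3-methyl-3-[(1E,4S)-6-(tert-butyldimethylsilyloxy)-4-methylhex-1-en-1-yl]cyclohex-1-en-1-olate | Br[Mg]OC1=C[C@@](C)(/C=C/C[C@H](C)CCO[Si](C)(C)C(C)(C)C)CCC1
F4 | step 9 | triethyl({(3R)-2-[(2Z)-3-iodobut-2-en-1-yl]-3-methyl-3-[(1E,4S)-6-(tert-butyldimethylsilyloxy)-4-methylhex-1-en-1-yl]cyclohex-1-en-1-yl}oxy)silane | CC[Si](CC)(CC)OC1=C(C/C=C(/C)I)[C@@](C)(/C=C/C[C@H](C)CCO[Si](C)(C)C(C)(C)C)CCC1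
F5 | step 10 | (3R)-2-[(2Z)-3-iodobut-2-en-1-yl]-3-methyl-3-[(1E,4S)-6-(tert-butyldimethylsilyloxy)-4-methylhex-1-en-1-yl]cyclohexan-1-one (C2 epimers) | O=C1CCC[C@](C)(/C=C/C[C@H](C)CCO[Si](C)(C)C(C)(C)C)C1C/C=C(/C)I
F6 | step 10 | (9S,10R,13S)-15-(tert-butyldimethylsilyloxy)-18,19-dinorlabd-7-en-4-one (C5 epimers) | O=C1CCC[C@]2(C)[C@@H](CC[C@H](C)CCO[Si](C)(C)C(C)(C)C)C(C)=CCC12
F7 | step 12 | (9S,10R,13S)-15-(tert-butyldimethylsilyloxy)-18-norlabda-4,7-dien-19-oic acid | OC(=O)C1=C2CC=C(C)[C@H](CC[C@H](C)CCO[Si](C)(C)C(C)(C)C)[C@@]2(C)CCC1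
F8 | step 12 | (4S,5R,9S,10R,13S)-15-(tert-butyldimethylsilyloxy)labd-7-en-19-oic acid | OC(=O)[C@@]1(C)CCC[C@]2(C)[C@@H](CC[C@H](C)CCO[Si](C)(C)C(C)(C)C)C(C)=CC[C@@H]12
F9 | step 14 | (4S,5R,9S,10R,13S)-15-(tert-butyldimethylsilyloxy)labd-7-en-19-yl 2-[bis(2,2,2-trifluoroethoxy)phosphoryl]propanoate (epimers at the phosphonate α-carbon) | CC(C(=O)OC[C@@]1(C)CCC[C@]2(C)[C@@H](CC[C@H](C)CCO[Si](C)(C)C(C)(C)C)C(C)=CC[C@@H]12)P(=O)(OCC(F)(F)F)OCC(F)(F)F
A1 | alternative 1 | methyl (3S,6E,10E,14Z)-16-acetoxy-3,7,11,15-tetramethylhexadeca-6,10,14-trienoate | COC(=O)C[C@@H](C)CC/C=C(\C)CC/C=C(\C)CC/C=C(/C)COC(C)=O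
A2 | alternative 1 | methyl (4S,5R,9S,10R,13S)-19-acetoxylabd-7-en-15-oate | CC(=O)OC[C@@]1(C)CCC[C@]2(C)[C@@H](CC[C@H](C)CC(=O)OC)C(C)=CC[C@@H]12
A3 | alternative 2 | 19-(tert-butyldimethylsilyloxy)-11-iododrim-7-ene (ring stereocentres as in 30) | CC(C)(C)[Si](C)(C)OC[C@@]1(C)CCC[C@]2(C)[C@@H](CI)C(C)=CC[C@@H]12
A4 | alternative 3 | methyl (3S,6E,8Z)-9-[(6S)-6-(tert-butyldimethylsilyloxymethyl)-2,6-dimethylcyclohex-1-en-1-yl]-3,7-dimethylnona-6,8-dienoate | CC1=C(/C=C\C(C)=C\CC[C@H](C)CC(=O)OC)[C@@](C)(CO[Si](C)(C)C(C)(C)C)CCC1
A5 | alternative 3 | methyl (4S,9S,10R,13S)-19-(tert-butyldimethylsilyloxy)labda-5,7-dien-15-oate | CC(C)(C)[Si](C)(C)OC[C@@]1(C)CCC[C@]2(C)[C@@H](CC[C@H](C)CC(=O)OC)C(C)=CC=C12
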